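One number first.

    nucleophile + acid set free ⇌ protonated nucleophile, settled at all times (K1 = 990 M⁻¹)
    electrophile + acid set free ⇌ idle adduct, settled at all times (K2 = 14 M⁻¹)
    acid set free + scavenger → scavenged by-product (k3 = 400 M⁻¹ h⁻¹)
    electrophile + nucleophile ⇌ acid set free + target (K4 = 2.6, k4 = 1.1 M⁻¹ h⁻¹)

| setting | summer | dawn | midnight |
|---|---|---|---|
| electrophile | 0.050 M | 0.050 M | 0.050 M |
| nucleophile | 3.00 equiv | 3.00 equiv | 3.00 equiv |
| scavenger | 1.00 equiv | 1.50 equiv | 2.20 equiv |
| time | 12 h | 12 h | 12 h |

1. part of the electrophile that has reacted at the end, summer
2. part of the electrophile that has reacted at the end, dawn
3. part of the electrophile that has reacted at the end, midnight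
4. what raising the equivalents of scavenger from its lowest to its highest value here does to the part of the electrophile that has reacted (changes below 5 percentage points count as none) (it rises / no change / it falls)

- what is said of acid set free includes idle adduct
- run time (summer): 12 h

Multiply the forward rate constant of target formation by the nucleophile as charged and by the run time. You get the exposure 1.98, the e-foldings open to the electrophile with its partner held at its charge (pseudo-first-order). Work in fractions of the charge, and put the first answer back, since the nucleophile falls as it is used:

First round: part reacted = one minus e to the minus exposure = 86.2%

Second round: nucleophile at its middle level = 85.6% of its charge, exposure 1.70, part reacted 81.7%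

Was one number enough? It holds no scavenger, so it says 81.7% for summer, dawn and midnight alike. In summer the half-life of free acid against the scavenger as charged is 2.1 min, far shorter than the 4.2 h of the electrophile by the forward step with the nucleophile as charged. But at the start of summer the nucleophile binds acid with a weight of 150, against 0.70 for the electrophile, and my number does not count that nucleophile as lost. So I take 81.7% as somewhat high, and expect no change across the flasks.

The forecast is lower than my figure: 77%, 78% and 79%, with no change, and it says “Acid parked on the nucleophile trims this by only a few points, and extra scavenger recovers just a point or two”.

The simulation gives 76.9% for summer, 77.7% for dawn and 78.4% for midnight, a change of 1.5 percentage points, so no change. Now take the neighbour of summer charged with 1.20 equiv of nucleophile, time unchanged: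

Exposure 0.792, first round 54.7%, second round 45.7%

That neighbour gives 43.6% reacted, with 56.4% of its electrophile still unbound at the end.

(The numbers of this flask were chosen freely; the result is computed.)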